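**Retrosynthetic overview**

- Feature: in the 5,7-dimethoxyflavan ring system the C4 methine sits on C4a, whose neighbour C8a carries the pyran oxygen O1. C4–C4a–C8a–O1 is therefore a masked o-quinone methide (an oxa-diene), and C2–C3 with the 4-oxyphenyl group on C2 is a styrene.
- Key disconnection: the three pyran-ring bonds C4–C4a, C3–C4 and O1–C2 are cut together, giving 3,5-dimethoxyphenol, a protected (S)-flavanone-8-carbaldehyde and 4-benzyloxystyrene. A chiral phosphoric acid sets C4 and acid equilibration sets C2 trans to it.
- Aldehyde: the C8 formyl group comes from the C8 iodide, and the iodide from iodination of (S)-5,7-bis(benzyloxy)flavanone. The flavanone is made by rhodium-catalysed asymmetric phenyl addition to 5,7-bis(benzyloxy)chromone, because base-mediated benzylation of a preformed 5-hydroxyflavanone would open it to the chalcone and racemise C2.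
- Ring order: the pyranone ring of the flavanone (as chromone) first, then its C2 centre, then the pyran ring of the flavan in the key step; hydrogenolysis of three benzyl ethers ends the route.

Key step: step 6

Assumption: the (S)-bisphosphine of step 2 and the (R)-phosphoric acid of step 6 are taken to give the 2S flavanone centre and the 4R flavan centre (the antipodal ligand or acid is used if either sense proves opposite), and the dibenzylated acetophenone is taken as purchasable (otherwise one benzylation from 2,4,6-trihydroxyacetophenone).

**Route**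

Step 1
Reactants: 1 1-[2,4-bis(benzyloxy)-6-hydroxyphenyl]ethan-1-one
Product: 3 5,7-bis(benzyloxy)-4H-chromen-4-one, via enaminone 2 (not isolated)
Conditions: Me2NCH(OMe)2 (3 equiv), PhMe, 100 °C; then conc. HCl, CH2Cl2, 40 °C
Reagents that add atoms: N,N-dimethylformamide dimethyl acetal, COC(OC)N(C)C
Why: Condensation of the acetyl methyl group with the formamide acetal gives the (E)-enaminone, and acid then drives conjugate addition of the phenol and loss of dimethylamine (enaminone route to 3-unsubstituted chromones), so the former 6-OH becomes O1 and the benzyl ethers sit unambiguously at C5 and C7.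

Step 2
Reactants: 3 5,7-bis(benzyloxy)-4H-chromen-4-one; 4 phenylboronic acid
Product: 5 (2S)-5,7-bis(benzyloxy)-2-phenylchroman-4-one
Conditions: 4 (3 equiv), [Rh(OH)(cod)]2 (2.5 mol %), (S)-2,2'-bis[bis(3,4,5-trifluorophenyl)phosphino]-6,6'-dimethoxy-1,1'-biphenyl (5.5 mol %), PhMe/H2O (10:1), 20 °C
Reagents that add atoms: none
Why: Hayashi–Miyaura rhodium-catalysed asymmetric 1,4-addition of the arylboronic acid to the chromone enone, in which the base-free hydroxorhodium complex of the electron-poor atropisomeric bisphosphine delivers phenyl to one face of C2=C3 (2S expected with the (S)-ligand by analogy with (S)-BINAP and cyclohexenone) and the neutral, cool conditions avoid the retro-oxa-Michael opening that racemises flavanones.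

Step 3
Reactants: 5 (2S)-5,7-bis(benzyloxy)-2-phenylchroman-4-one
Product: 6 (2S)-5,7-bis(benzyloxy)-8-iodo-2-phenylchroman-4-one
Conditions: NIS (1.1 equiv), CF3CO2H (0.3 equiv), MeCN, 0 → 23 °C
Reagents that add atoms: N-iodosuccinimide, O=C1CCC(=O)N1I
Why: Electrophilic aromatic iodination by acid-activated NIS, in which C6 and C8 are both activated by three oxygens but the peri carbonyl turns the 5-benzyloxy group toward C6, so the less hindered C8 between O1 and 7-OBn should react, as is the rule for 5-O-alkylated 5,7-dioxygenated flavonoids, while C2 is untouched by the mild acid.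

Step 4
Reactants: 6 (2S)-5,7-bis(benzyloxy)-8-iodo-2-phenylchroman-4-one
Product: 7 (2S)-5,7-bis(benzyloxy)-4-oxo-2-phenylchroman-8-carbaldehyde
Conditions: CO (3 atm), Pd(PPh3)4 (5 mol %), Bu3SnH (1.2 equiv, added over 4 h), THF, 50 °C
Reagents that add atoms: carbon monoxide, [C-]#[O+]
Why: Palladium-catalysed reductive carbonylation (formylation) of the aryl iodide by oxidative addition to zerovalent palladium, CO insertion and hydride transfer from the tin hydride, run without base so the flavanone cannot open, with slow hydride addition under CO pressure keeping acyl formation ahead of direct reduction.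

Step 5
Reactants: 8 4-(benzyloxy)benzaldehyde
Product: 9 1-(benzyloxy)-4-vinylbenzene (4-benzyloxystyrene)
Conditions: Ph3PCH3Br (1.3 equiv), KOtBu (1.25 equiv), THF, 0 → 23 °C
Reagents that add atoms: methyltriphenylphosphonium bromide, C[P+](c1ccccc1)(c1ccccc1)c1ccccc1.[Br-]
Why: Wittig methylenation of a non-enolisable aromatic aldehyde with the unstabilised ylide made in the flask, to which the benzyl ether is inert.

Step 6
Reactants: 7 (2S)-5,7-bis(benzyloxy)-4-oxo-2-phenylchroman-8-carbaldehyde; 9 4-benzyloxystyrene; 10 3,5-dimethoxyphenol
Product: 14 (2S)-5,7-bis(benzyloxy)-8-[(2S,4R)-2-(4-benzyloxyphenyl)-5,7-dimethoxychroman-4-yl]-2-phenylchroman-4-one (2,4-trans tri-O-benzyl ether of the target), via diarylcarbinol 11 (not isolated), via o-quinone methide 12 (not isolated), via 2,4-cis chroman 13 (not isolated)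
Conditions: 7 (1 equiv), 9 (3 equiv), (R)-3,3'-bis(2,4,6-triisopropylphenyl)-1,1'-binaphthyl-2,2'-diyl hydrogen phosphate ((R)-TRIP, 10 mol %), 5 Å MS, PhMe, 40 °C, 10 (1.2 equiv) added slowly; then TsOH·H2O (20 mol %), 23 °C
Reagents that add atoms: none
Why: Proposed new method: the phosphoric acid, hydrogen-bonded to both the phenol OH of 10 and the aldehyde oxygen of 7, should mediate ortho-hydroxyalkylation (C4–C4a) to carbinol 11, which loses water to o-quinone methide 12, held as a hydrogen-bonded ion pair with the chiral phosphate; styrene 9 then adds with its CH2 terminus to the methide carbon (C3–C4) and the phenolic oxygen captures the resulting 4-benzyloxybenzylic cation (O1–C2). The closest known reaction types are the phosphoric acid-catalysed [4+2] cycloaddition of o-quinone methides released from o-hydroxybenzyl alcohols with electron-rich styrenes, and the three-component chroman synthesis from phenols, aldehydes and alkenes under achiral acid or boronic acid templating; their merger into one catalytic asymmetric operation is the new element. The pyran ring closes in an inverse-electron-demand oxa-[4+2] (hetero-Diels–Alder) sense, either concerted and asynchronous or stepwise by six-membered-ring capture of the benzylic cation by oxygen. C4 is set by the phosphate, which sits on the quinone methide oxygen next to the methide carbon and blocks one face to the incoming styrene (4R expected), the fixed flavanone centre turning any C4 error into a separable diastereomer. C2 is set thermodynamically, because the cyclic 4-alkoxybenzylic ether ionises reversibly once TsOH is added, so the kinetic 2,4-cis chroman 13 drains into the trans isomer with the 4-aryl group pseudoaxial, away from 5-OMe, and the 2-aryl group equatorial, while reclosure of the open cation is much faster than loss of styrene and leaves C4 intact. The step needs ortho rather than para attack on 10, favoured by the two-point binding of phenol and aldehyde on the catalyst, and one mode of closure only, secured because 10 carries the sole free hydroxyl, its two ortho carbons are equivalent and every flavanone oxygen is benzylated or in a ring; slow addition of 10 with excess 9 limits capture of the cation by a second phenol, and the ketone-conjugated flavanone ring keeps aldehyde and cation electrophilic.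

Step 7
Reactants: 14 (2S)-5,7-bis(benzyloxy)-8-[(2S,4R)-2-(4-benzyloxyphenyl)-5,7-dimethoxychroman-4-yl]-2-phenylchroman-4-one
Product: 15 (2S)-5,7-dihydroxy-8-[(2S,4R)-2-(4-hydroxyphenyl)-5,7-dimethoxychroman-4-yl]-2-phenylchroman-4-one (CNP0188217.1)
Conditions: H2 (1 atm), 10% Pd/C, EtOAc/MeOH (1:1), 23 °C
Reagents that add atoms: none
Why: Catalytic hydrogenolysis of the three aryl benzyl ethers, which is much faster than cleavage of the ring benzylic C–O bonds of the flavan and flavanone or reduction of the hydrogen-bonded aryl ketone, so the three stereocentres and both methyl ethers are kept if the reaction is stopped once debenzylation is complete.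

**Compound list**

1 | 1-[2,4-bis(benzyloxy)-6-hydroxyphenyl]ethan-1-one | CC(=O)c1c(O)cc(OCc2ccccc2)cc1OCc1ccccc1 | starting material
2 | (E)-1-[2,4-bis(benzyloxy)-6-hydroxyphenyl]-3-(dimethylamino)prop-2-en-1-one | CN(C)/C=C/C(=O)c1c(O)cc(OCc2ccccc2)cc1OCc1ccccc1 | intermediate
3 | 5,7-bis(benzyloxy)-4H-chromen-4-one | O=C1C=COc2cc(OCc3ccccc3)cc(OCc3ccccc3)c12 | intermediate
4 | phenylboronic acid | OB(O)c1ccccc1 | starting material
5 | (2S)-5,7-bis(benzyloxy)-2-phenylchroman-4-one | O=C1C[C@@H](c2ccccc2)Oc2cc(OCc3ccccc3)cc(OCc3ccccc3)c12 | intermediate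
6 | (2S)-5,7-bis(benzyloxy)-8-iodo-2-phenylchroman-4-one | O=C1C[C@@H](c2ccccc2)Oc2c(I)c(OCc3ccccc3)cc(OCc3ccccc3)c12 | intermediate
7 | (2S)-5,7-bis(benzyloxy)-4-oxo-2-phenylchroman-8-carbaldehyde | O=Cc1c(OCc2ccccc2)cc(OCc2ccccc2)c2c1O[C@H](c1ccccc1)CC2=O | intermediate
8 | 4-(benzyloxy)benzaldehyde | O=Cc1ccc(OCc2ccccc2)cc1 | starting material
9 | 1-(benzyloxy)-4-vinylbenzene | C=Cc1ccc(OCc2ccccc2)cc1 | intermediate
10 | 3,5-dimethoxyphenol | COc1cc(O)cc(OC)c1 | starting material
11 | (2S)-5,7-bis(benzyloxy)-8-[hydroxy(2-hydroxy-4,6-dimethoxyphenyl)methyl]-2-phenylchroman-4-one, both carbinol epimers | COc1cc(O)c(C(O)c2c(OCc3ccccc3)cc(OCc3ccccc3)c3c2O[C@H](c2ccccc2)CC3=O)c(OC)c1 | intermediate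
12 | (2S)-5,7-bis(benzyloxy)-8-[(2,4-dimethoxy-6-oxocyclohexa-2,4-dien-1-ylidene)methyl]-2-phenylchroman-4-one, alkene geometry not fixed | O=C1C=C(OC)C=C(OC)C1=Cc1c(OCc2ccccc2)cc(OCc2ccccc2)c2c1O[C@H](c1ccccc1)CC2=O | intermediate
13 | (2S)-5,7-bis(benzyloxy)-8-[(2R,4R)-2-(4-benzyloxyphenyl)-5,7-dimethoxychroman-4-yl]-2-phenylchroman-4-one, 2,4-cis | COc1cc(OC)c2c(c1)O[C@@H](c1ccc(OCc3ccccc3)cc1)C[C@H]2c1c(OCc3ccccc3)cc(OCc3ccccc3)c2c1O[C@H](c1ccccc1)CC2=O | intermediate
14 | (2S)-5,7-bis(benzyloxy)-8-[(2S,4R)-2-(4-benzyloxyphenyl)-5,7-dimethoxychroman-4-yl]-2-phenylchroman-4-one, 2,4-trans | COc1cc(OC)c2c(c1)O[C@H](c1ccc(OCc3ccccc3)cc1)C[C@H]2c1c(OCc3ccccc3)cc(OCc3ccccc3)c2c1O[C@H](c1ccccc1)CC2=O | intermediate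
15 | (2S)-5,7-dihydroxy-8-[(2S,4R)-2-(4-hydroxyphenyl)-5,7-dimethoxychroman-4-yl]-2-phenylchroman-4-one, 2,4-trans | COc1cc(OC)c2c(c1)O[C@H](c1ccc(O)cc1)C[C@H]2c1c(O)cc(O)c2c1O[C@H](c1ccccc1)CC2=O | target

**Step count**

Total step count: 7. Longest linear sequence: 6 steps (1 → 3 → 5 → 6 → 7 → 14 → 15); step 5 is a one-step side branch.

**Steps most likely to fail**

Step 6. The three-component process may be diverted by para attack on the phenol, by capture of the diarylmethyl cation by a second phenol instead of the styrene, by cationic oligomerisation of the styrene, or by weak facial control because the styrene offers the catalyst no hydrogen-bond handle. The fallback uses known chemistry, sets out from 7 and 10 and makes the C4–C4a bond separately and ortho-specifically on a boron template. Heating 7, 10 and PhB(OH)2 with catalytic propionic acid in toluene under azeotropic removal of water should give 4-[(2S)-5,7-bis(benzyloxy)-4-oxo-2-phenylchroman-8-yl]-5,7-dimethoxy-2-phenyl-4H-1,3,2-benzodioxaborine F1, the aldehyde carbon being delivered to the ortho carbon within the aryloxyboronate. Exchange of F1 with propane-1,3-diol releases carbinol 11, here isolated. Carbinol 11 and styrene 9 are then combined in the two-component phosphoric acid-catalysed o-quinone methide/styrene [4+2] cycloaddition ((R)-TRIP, 5 Å MS, PhMe), followed by the same TsOH equilibration. If facial control is still poor, the C4 epimers are diastereomers and are separated by chromatography. The fallback comes back to the route at 14.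

Step 3. Iodination may occur at C6 in competition with C8, or go on to the diiodide. The fallback sets out from 1 and places the iodine before the heterocycle is built, where the free phenol directs it. Benzyltrimethylammonium dichloroiodate with CaCO3 in CH2Cl2/MeOH should iodinate ortho to the hydroxyl and give 1-[4,6-bis(benzyloxy)-2-hydroxy-3-iodophenyl]ethan-1-one F2. The conditions of step 1 then give 5,7-bis(benzyloxy)-8-iodo-4H-chromen-4-one F3, in which the iodine is necessarily at C8 because the hydroxyl next to it has become O1. The conditions of step 2 with 4 then add phenyl to F3; the carbon–iodine bond is expected to survive the hydroxorhodium catalyst at 20 °C. The fallback comes back to the route at 6.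

Step 4. Hydrodeiodination may outpace CO insertion at the doubly ortho-substituted arylpalladium intermediate. The fallback sets out from 6 and brings in the formyl carbon as a vinyl group. Stille coupling of 6 with tributyl(vinyl)stannane (Pd(PPh3)4, PhMe, 100 °C) should give (2S)-5,7-bis(benzyloxy)-2-phenyl-8-vinylchroman-4-one F4. Lemieux–Johnson cleavage of F4 (OsO4 cat., NaIO4, 2,6-lutidine, dioxane/H2O, 23 °C) then gives the aldehyde. Both operations are neutral and leave C2 alone. The fallback comes back to the route at 7.

Further compounds
F1 | step 6 | 4-[(2S)-5,7-bis(benzyloxy)-4-oxo-2-phenylchroman-8-yl]-5,7-dimethoxy-2-phenyl-4H-1,3,2-benzodioxaborine, both C4 epimers | COc1cc(OC)c2c(c1)OB(c1ccccc1)OC2c1c(OCc3ccccc3)cc(OCc3ccccc3)c3c1O[C@H](c1ccccc1)CC3=O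
F2 | step 3 | 1-[4,6-bis(benzyloxy)-2-hydroxy-3-iodophenyl]ethan-1-one | CC(=O)c1c(O)c(I)c(OCc2ccccc2)cc1OCc1ccccc1
F3 | step 3 | 5,7-bis(benzyloxy)-8-iodo-4H-chromen-4-one | O=C1C=COc2c(I)c(OCc3ccccc3)cc(OCc3ccccc3)c12
F4 | step 4 | (2S)-5,7-bis(benzyloxy)-2-phenyl-8-vinylchroman-4-one | C=Cc1c(OCc2ccccc2)cc(OCc2ccccc2)c2c1O[C@H](c1ccccc1)CC2=O
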